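**Retrosynthetic overview**
- The strategy rests on the dihydropyran ring of the chroman. C2, which carries the methyl group, lies between O1 and C3 at the oxidation level of acetaldehyde. C4 is a doubly benzylic carbon whose cation is stabilized by O1 through the benzene ring and is bonded to C4 of 1,8-dimethoxynaphthalene, para to a methoxy group.
- Last disconnection: the C5–O pivalate, which only tempers the phenol ring during the cationic step.
- Key disconnection: O1–C2, C2–C3 and C4–C1'(naphthyl) together, back to 3-hydroxy-2-vinylphenyl pivalate, acetaldehyde and 1,8-dimethoxynaphthalene (Prins cyclization ended by Friedel–Crafts capture under a chiral Brønsted acid).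
- Ring order: the benzene and naphthalene rings are bought; the dihydropyran ring (O1–C2–C3–C4–C4a–C8a) is the only ring formed, in the key step.
- The vinylphenol comes from 2,6-dihydroxybenzaldehyde by monopivaloylation and Wittig methylenation; the arene comes from naphthalene-1,8-diol by methylation.

Key step: step 4

Assumption: the target is the trans (2R,4S) isomer; the chiral acid ("acid A") is the N,N'-bis(trifluoromethanesulfonyl) imidodiphosphorimidate of two like-handed 3,3'-bis(4-tert-butylphenyl)-1,1'-bi-2-naphthol units, and since its sense of induction at C2 cannot be predicted, the single enantiomer that leads to the (2R) series is chosen by trial.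

Step 1
Reactants: 1 2,6-dihydroxybenzaldehyde; 2 pivaloyl chloride
Product: 3 2-formyl-3-hydroxyphenyl pivalate
Conditions: 2 (1.05 equiv), Et3N (1.2 equiv), CH2Cl2, −20 → 0 °C
Reagents that add atoms: none
Why: O-Acylation of a phenol by an acid chloride; once one hydroxyl is esterified the other is held in a strong hydrogen bond to the aldehyde oxygen and flanked by the formyl group, so one equivalent of the bulky chloride should stop at the monoester.

Step 2
Reactants: 3 2-formyl-3-hydroxyphenyl pivalate
Product: 4 3-hydroxy-2-vinylphenyl pivalate
Conditions: Ph3PCH3Br (2.4 equiv), KOtBu (2.3 equiv), THF, 0 °C; then 3, −20 °C → rt; aq NH4Cl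
Reagents that add atoms: methyltriphenylphosphonium bromide, C[P+](c1ccccc1)(c1ccccc1)c1ccccc1.[Br-]
Why: Wittig methylenation, which tolerates a free ortho phenol when a second equivalent of ylide takes up the acidic proton (as for salicylaldehyde); the hindered pivalate sits meta to the phenoxide, cannot migrate to it, and should outlast the ylide at low temperature.

Step 3
Reactants: 5 naphthalene-1,8-diol
Product: 6 1,8-dimethoxynaphthalene
Conditions: MeI (4 equiv), K2CO3 (4 equiv), DMF, rt → 50 °C, argon
Reagents that add atoms: iodomethane, CI
Why: Williamson ether synthesis (double SN2 O-methylation of the peri diol); excess reagent in a polar aprotic solvent should push the hydrogen-bonded monoether on to the diether, and argon keeps the electron-rich naphtholate from air oxidation.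

Step 4
Reactants: 4 3-hydroxy-2-vinylphenyl pivalate; 7 acetaldehyde; 6 1,8-dimethoxynaphthalene
Product: 11 (2R,4S)-4-(4,5-dimethoxynaphthalen-1-yl)-2-methylchroman-5-yl pivalate, via aryl oxocarbenium ion 8 (not isolated), via chroman-4-yl cation 9 (not isolated), via chroman-4-ol 10 (not isolated)
Conditions: 7 (1.2 equiv), acid A (5 mol%), toluene, −40 °C; then 6 (2 equiv), 5 Å MS, −40 → 0 °C
Reagents that add atoms: none
Why: Proposed new method: acid A condenses the phenol oxygen of 4 with 7 to the hemiacetal and ionizes it to the aryl oxocarbenium ion 8 (O1–C2), the terminal carbon of the ortho vinyl group attacks C2 in a 6-endo-trig closure of the dihydropyran ring (C2–C3), and the resulting O1-stabilized benzylic C4 cation 9 is held reversibly by the liberated water as chroman-4-ol 10 until 6 is added and attacks 9 through its C4, para to a methoxy group (C4–aryl bond). The closest known reactions are Prins cyclizations of aldehydes with homoallylic alcohols under chiral imidodiphosphorimidate catalysis, Lewis acid Prins cyclizations that end in a Friedel–Crafts arylation, and acid-catalysed dehydrative arylation of benzylic chroman-4-ols; what is new is an aryl oxocarbenium ion as the electrophile under a chiral anion. C2 is set in the C–C bond-forming event by the chiral anion, which is paired with 8 in its confined pocket and leaves one face of the oxocarbenium carbon open to the vinyl group. C4 is set by the substrate: 6 adds axially to the half-chair of 9 on the face away from the pseudoequatorial C2 methyl group, and the trans isomer, with the aryl group pseudoaxial beside the C5 pivalate, is also the more stable one. The step needs chemoselectivity for the phenol oxygen over the electron-rich arene in the reaction with 7, secured by adding 6 only after 4 is consumed, and regioselectivity on 6, secured by the higher nucleophilicity and lower hindrance of the position para to a methoxy group. The pivalate lowers the nucleophilicity of the benzene ring so that neither 7 nor 9 should alkylate it.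

Step 5
Reactants: 11 (2R,4S)-4-(4,5-dimethoxynaphthalen-1-yl)-2-methylchroman-5-yl pivalate
Product: 12 cladonaphchrom A, (2R,4S)-4-(4,5-dimethoxynaphthalen-1-yl)-2-methylchroman-5-ol
Conditions: K2CO3 (2 equiv), MeOH, rt → 45 °C; aq NH4Cl
Reagents that add atoms: none
Why: Base-mediated transesterification (methanolysis) of an aryl ester, driven by the good phenoxide leaving group; the aryl methyl ethers, the chroman ether and both stereocenters, which bear no acidic or leaving group under these conditions, should be untouched.

**Compound list**
1 | 2,6-dihydroxybenzaldehyde | O=Cc1c(O)cccc1O | starting material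
2 | pivaloyl chloride | CC(C)(C)C(=O)Cl | starting material
3 | 2-formyl-3-hydroxyphenyl pivalate | O=Cc1c(O)cccc1OC(=O)C(C)(C)C | intermediate
4 | 3-hydroxy-2-vinylphenyl pivalate | C=Cc1c(O)cccc1OC(=O)C(C)(C)C | intermediate
5 | naphthalene-1,8-diol | Oc1cccc2cccc(O)c12 | starting material
6 | 1,8-dimethoxynaphthalene | COc1cccc2cccc(OC)c12 | intermediate
7 | acetaldehyde | CC=O | starting material
8 | ethylidene[3-(pivaloyloxy)-2-vinylphenyl]oxonium ion (aryl oxocarbenium ion, formed in the flask) | C=Cc1c(OC(=O)C(C)(C)C)cccc1[O+]=CC | intermediate
9 | (2R)-2-methyl-5-(pivaloyloxy)chroman-4-yl cation (formed in the flask) | C[C@@H]1C[CH+]c2c(OC(=O)C(C)(C)C)cccc2O1 | intermediate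
10 | (2R)-4-hydroxy-2-methylchroman-5-yl pivalate, both C4 epimers (formed in the flask) | C[C@@H]1CC(O)c2c(OC(=O)C(C)(C)C)cccc2O1 | intermediate
11 | (2R,4S)-4-(4,5-dimethoxynaphthalen-1-yl)-2-methylchroman-5-yl pivalate (2,4-trans) | COc1cccc2c([C@@H]3C[C@@H](C)Oc4cccc(OC(=O)C(C)(C)C)c43)ccc(OC)c12 | intermediate
12 | cladonaphchrom A, (2R,4S)-4-(4,5-dimethoxynaphthalen-1-yl)-2-methylchroman-5-ol (2,4-trans) | COc1cccc2c([C@@H]3C[C@@H](C)Oc4cccc(O)c43)ccc(OC)c12 | target

**Step count**
Total: 5 steps. Longest linear sequence: 4 steps (steps 1, 2, 4, 5 from 2,6-dihydroxybenzaldehyde); step 3 is a one-step side branch.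

**Steps most likely to fail**

1. Step 4 (Proposed new method). The aldehyde and the styrene may be drawn off into intermolecular Prins addition, the vinylphenol may dimerize under the acid before the hemiacetal ionizes, the cation may be consumed by oligomerization before the arene arrives, or the chiral anion may discriminate the faces of the aryl oxocarbenium ion poorly, giving low enantiomeric purity at C2. The fallback sets out from 4 and takes C2 from the chiral pool. Mitsunobu etherification of 4 with commercial (S)-but-3-en-2-ol (PPh3, diisopropyl azodicarboxylate, THF, 0 °C → rt) should proceed with inversion to (R)-3-(but-3-en-2-yloxy)-2-vinylphenyl pivalate F1. Ring-closing metathesis of F1 with the second-generation Grubbs catalyst RuCl2(=CHPh)(PCy3)(H2IMes) in CH2Cl2 at 40 °C should give (R)-2-methyl-2H-chromen-5-yl pivalate F2. Protonation of F2 at C3 by a catalytic achiral acid (Tf2NH, CH2Cl2, −40 °C) in the presence of 6 regenerates cation 9, and the same axial Friedel–Crafts capture (acid-catalysed hydroarylation of a 2H-chromene) should give 11, where the route is rejoined.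

2. Step 2. Acyl transfer from the pivalate to the ylide or to the phenoxide, and slow olefination of the phenoxide-deactivated aldehyde, may erode the ester; the vinylphenol may also polymerize on work-up. The fallback sets out from 3 and removes the free phenol during the olefination. Silylation (TBSCl, imidazole, DMF, rt) should give 3-(tert-butyldimethylsilyloxy)-2-formylphenyl pivalate F3. Wittig methylenation of the now fully electrophilic aldehyde with only 1.1 equiv of Ph3P=CH2 (THF, −78 → 0 °C) should give 3-(tert-butyldimethylsilyloxy)-2-vinylphenyl pivalate F4. Buffered desilylation (Bu4NF, AcOH, THF, 0 °C) should return 4.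

3. Step 5. Methanolysis may stall because the pivalate carbonyl is shielded by its own tert-butyl group and by the pseudoaxial naphthyl group on the neighbouring C4. The fallback sets out from 11 and changes from solvolysis to reductive cleavage: i-Bu2AlH (3 equiv, CH2Cl2, −78 °C, Rochelle salt work-up) should deliver hydride to the ester carbonyl and release 12 directly; no new compound is made on this way (F0).

**Further compounds**
F1 | step 4 | (R)-3-(but-3-en-2-yloxy)-2-vinylphenyl pivalate | C=C[C@@H](C)Oc1cccc(OC(=O)C(C)(C)C)c1C=C
F2 | step 4 | (R)-2-methyl-2H-chromen-5-yl pivalate | C[C@@H]1C=Cc2c(OC(=O)C(C)(C)C)cccc2O1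
F3 | step 2 | 3-(tert-butyldimethylsilyloxy)-2-formylphenyl pivalate | CC(C)(C)[Si](C)(C)Oc1cccc(OC(=O)C(C)(C)C)c1C=O
F4 | step 2 | 3-(tert-butyldimethylsilyloxy)-2-vinylphenyl pivalate | CC(C)(C)[Si](C)(C)Oc1cccc(OC(=O)C(C)(C)C)c1C=C
F0 | step 5 | none | none
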